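Ring A is disconnected as a whole. Its substitution pattern, oxygen on C5 and C7 with the prenyl group on C6 between them and fusion through C4a–C8a to pyranone ring C, is what a vinylketene and a siloxyalkyne deliver. One operation (photochemical Wolff rearrangement, ketene–alkyne [2+2] cycloaddition, 4π ring opening, 6π electrocyclisation) should form C8–C8a, C5–C6, C7–C8 and C4a–C5 and place the prenyl group unambiguously. The precursors are a 5-aryl-4-pyranone bearing a diazoacetyl group at C2, assembled from kojic acid and a silyl-protected catechol boronate, and a prenyl-substituted triisopropylsiloxyalkyne made from prenyl bromide. A single buffered fluoride treatment then removes the three silyl groups.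

Key step: step 9

Remark: ring A atoms are named by chromen-4-one numbering (O1, C2, C3, C4, C4a, C5 to C8, C8a); C2 and C3 of the pyranone in the precursor become C8a and C4a. The target has no stereocentre.

Step 1
Reactants: 1 4-bromocatechol
Product: 2 4-bromo-1,2-bis(tert-butyldimethylsilyloxy)benzene
Conditions: TBSCl (2.4 equiv), imidazole (5 equiv), DMF, rt
Reagents that add atoms: tert-butyldimethylsilyl chloride, CC(C)(C)[Si](C)(C)Cl
Why: Standard O-silylation of both phenols with a silyl chloride and imidazole, to which the aryl bromide is inert.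

Step 2
Reactants: 2 4-bromo-1,2-bis(tert-butyldimethylsilyloxy)benzene
Product: 3 2-[3,4-bis(tert-butyldimethylsilyloxy)phenyl]-4,4,5,5-tetramethyl-1,3,2-dioxaborolane
Conditions: B2pin2 (1.2 equiv), PdCl2(dppf) (3 mol %), KOAc (3 equiv), dioxane, 85 °C
Reagents that add atoms: bis(pinacolato)diboron, CC1(C)OB(OC1(C)C)B1OC(C)(C)C(C)(C)O1
Why: Miyaura borylation of an aryl bromide, run with KOAc, a base too weak to cleave aryl silyl ethers.

Step 3
Reactants: 4 kojic acid
Product: 5 6-(hydroxymethyl)-4-oxo-4H-pyran-3-yl trifluoromethanesulfonate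
Conditions: PhNTf2 (1.05 equiv), Et3N (1.2 equiv), DMF, 0 °C to rt
Reagents that add atoms: N-phenylbis(trifluoromethanesulfonimide), O=S(=O)(N(c1ccccc1)S(=O)(=O)C(F)(F)F)C(F)(F)F
Why: Chemoselective O-triflation, since only the acidic enolic 5-OH is deprotonated by Et3N and the mild triflyl donor PhNTf2 does not react with the neutral primary alcohol.

Step 4
Reactants: 5 6-(hydroxymethyl)-4-oxo-4H-pyran-3-yl trifluoromethanesulfonate, 3 2-[3,4-bis(tert-butyldimethylsilyloxy)phenyl]-4,4,5,5-tetramethyl-1,3,2-dioxaborolane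
Product: 6 5-[3,4-bis(tert-butyldimethylsilyloxy)phenyl]-2-(hydroxymethyl)-4H-pyran-4-one
Conditions: PdCl2(dppf) (5 mol %), K3PO4 (2 equiv), dioxane/H2O 10:1, 60 °C
Reagents that add atoms: none
Why: Suzuki–Miyaura coupling of an electron-poor enol triflate, which adds oxidatively with ease, under a mild phosphate base chosen to spare the aryl silyl ethers and the free alcohol.

Step 5
Reactants: 6 5-[3,4-bis(tert-butyldimethylsilyloxy)phenyl]-2-(hydroxymethyl)-4H-pyran-4-one
Product: 7 5-[3,4-bis(tert-butyldimethylsilyloxy)phenyl]-4-oxo-4H-pyran-2-carboxylic acid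
Conditions: TEMPO (0.2 equiv), PhI(OAc)2 (2.2 equiv), MeCN/H2O 1:1, rt
Reagents that add atoms: water, O
Why: Oxoammonium (TEMPO/PhI(OAc)2) oxidation takes the primary alcohol through the readily hydrated aldehyde to the acid under near-neutral conditions that aryl silyl ethers tolerate.

Step 6
Reactants: 7 5-[3,4-bis(tert-butyldimethylsilyloxy)phenyl]-4-oxo-4H-pyran-2-carboxylic acid
Product: 9 1-{5-[3,4-bis(tert-butyldimethylsilyloxy)phenyl]-4-oxo-4H-pyran-2-yl}-2-diazoethan-1-one, via acid chloride 8 (not isolated)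
Conditions: (COCl)2 (1.2 equiv), DMF (cat.), CH2Cl2, 0 °C to rt, evaporate; then CH2N2 (1.5 equiv), Et3N (1.1 equiv), Et2O/THF, −10 to 0 °C; AcOH quench
Reagents that add atoms: diazomethane, C=[N+]=[N-]; oxalyl chloride, O=C(Cl)C(=O)Cl (chlorine of intermediate 8 only)
Why: Arndt–Eistert acylation of diazomethane in its Newman–Beal form, suitable because acid chloride 8 has no α-hydrogen, so Et3N only takes up HCl and a small excess of diazomethane at low temperature should acylate faster than it adds to the pyranone.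

Step 7
Reactants: 10 prenyl bromide
Product: 11 5-methylhex-4-en-1-yne
Conditions: HC≡CMgBr (1.3 equiv), CuCl (5 mol %), THF, 0 to 45 °C; fractional distillation
Reagents that add atoms: ethynylmagnesium bromide, C#C[Mg]Br
Why: CuCl-catalysed coupling of an allylic bromide with an alkynyl Grignard reagent, which favours substitution at the unhindered primary terminus and gives the skipped enyne.

Step 8
Reactants: 11 5-methylhex-4-en-1-yne
Product: 14 triisopropyl[(5-methylhex-4-en-1-yn-1-yl)oxy]silane, via lithium acetylide 12 (not isolated), via lithium ynolate 13 (not isolated)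
Conditions: n-BuLi, THF, −78 °C; LiOOt-Bu (from t-BuOOH and LiN(SiMe3)2), −78 to 0 °C; TIPSOTf, −78 °C to rt
Reagents that add atoms: tert-butyl hydroperoxide, CC(C)(C)OO; triisopropylsilyl trifluoromethanesulfonate, CC(C)[Si](OS(=O)(=O)C(F)(F)F)(C(C)C)C(C)C; n-butyllithium, [Li]CCCC (lithium of intermediates 12 and 13 only)
Why: Oxygenation of a lithium acetylide by lithium tert-butyl peroxide gives the lithium ynolate, which the hard silyl triflate traps on oxygen, and the bulky triisopropylsilyl group makes the siloxyalkyne isolable.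

Step 9
Reactants: 9 1-{5-[3,4-bis(tert-butyldimethylsilyloxy)phenyl]-4-oxo-4H-pyran-2-yl}-2-diazoethan-1-one, 14 triisopropyl[(5-methylhex-4-en-1-yn-1-yl)oxy]silane
Product: 19 3-[3,4-bis(tert-butyldimethylsilyloxy)phenyl]-5-hydroxy-6-(3-methylbut-2-en-1-yl)-7-(triisopropylsilyloxy)-4H-chromen-4-one, via pyranonylketene 15 (not isolated), via vinylcyclobutenone 16 (not isolated), via dienylketene 17 (not isolated), via 4aH-chromene-4,5-dione tautomer 18 (not isolated)
Conditions: 14 (1.5 equiv), hν (390–450 nm LEDs, Pyrex), degassed ClCH2CH2Cl, rt; then 80 °C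
Reagents that add atoms: none
Why: Long-wavelength light expels N2 from 9 with 1,2-shift of the pyranonyl group (photochemical Wolff rearrangement, forming C8–C8a) to give ketene 15, whose central carbon is attacked by the nucleophilic prenyl-bearing carbon of ynol ether 14 in a [2+2] cycloaddition (C5–C6 and C7–C8) that gives cyclobutenone 16. Heating opens 16 by reversible 4π electrocyclic cleavage to dienylketene 17, whose ketene carbon closes onto pyranone C3 (C4a–C5) to give 18, and enolisation of the doubly activated C4a–H then delivers phenol 19. The closest known reaction is the diazo ketone form of the Danheiser benzannulation with siloxyalkynes, established for alkenyl, aryl and heteroaryl diazo ketones; the pyranone C2=C3 bond, only weakly aromatic, takes the part of the vinyl group. The one new ring, carbocyclic ring A, closes by thermal disrotatory 6π electrocyclisation; the product has no stereocentre, the sp3 centres of 16 and 18 being lost on ring opening and tautomerisation. The selectivity required is the orientation of the ketene–alkyne cycloaddition and the site of ring closure: the oxygen-polarised alkyne can bond only through its prenyl-bearing carbon to the ketene carbonyl carbon, which puts prenyl on C6 between C5–OH and C7–OSi, and closure is possible only at pyranone C3 because the other neighbour of C2 is the ring oxygen. Light of 390–450 nm should be absorbed by the diazo ketone but not by the pyranone or isoflavone chromophores, and the trisubstituted prenyl alkene is far less ketenophilic than the siloxyalkyne, so both spectators should survive.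

Step 10
Reactants: 19 3-[3,4-bis(tert-butyldimethylsilyloxy)phenyl]-5-hydroxy-6-(3-methylbut-2-en-1-yl)-7-(triisopropylsilyloxy)-4H-chromen-4-one
Product: 20 6-prenylorobol
Conditions: TBAF (4 equiv), AcOH (4 equiv), THF, 0 °C to rt
Reagents that add atoms: none
Why: Fluoride-driven cleavage of the three aryl silyl ethers (desilylation through Si–F bond formation), buffered with AcOH so that neither strong base reaches the air-sensitive catechol nor strong acid the prenyl group next to the free phenols.

Compound list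
1 | 4-bromocatechol (4-bromobenzene-1,2-diol) | Oc1ccc(Br)cc1O | starting material
2 | 4-bromo-1,2-bis(tert-butyldimethylsilyloxy)benzene | CC(C)(C)[Si](C)(C)Oc1ccc(Br)cc1O[Si](C)(C)C(C)(C)C | intermediate
3 | 2-[3,4-bis(tert-butyldimethylsilyloxy)phenyl]-4,4,5,5-tetramethyl-1,3,2-dioxaborolane | CC(C)(C)[Si](C)(C)Oc1ccc(cc1O[Si](C)(C)C(C)(C)C)B1OC(C)(C)C(C)(C)O1 | intermediate
4 | kojic acid (5-hydroxy-2-(hydroxymethyl)-4H-pyran-4-one) | OCc1cc(=O)c(O)co1 | starting material
5 | 6-(hydroxymethyl)-4-oxo-4H-pyran-3-yl trifluoromethanesulfonate | OCc1cc(=O)c(OS(=O)(=O)C(F)(F)F)co1 | intermediate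
6 | 5-[3,4-bis(tert-butyldimethylsilyloxy)phenyl]-2-(hydroxymethyl)-4H-pyran-4-one | OCc1cc(=O)c(-c2ccc(O[Si](C)(C)C(C)(C)C)c(O[Si](C)(C)C(C)(C)C)c2)co1 | intermediate
7 | 5-[3,4-bis(tert-butyldimethylsilyloxy)phenyl]-4-oxo-4H-pyran-2-carboxylic acid | OC(=O)c1cc(=O)c(-c2ccc(O[Si](C)(C)C(C)(C)C)c(O[Si](C)(C)C(C)(C)C)c2)co1 | intermediate
8 | 5-[3,4-bis(tert-butyldimethylsilyloxy)phenyl]-4-oxo-4H-pyran-2-carbonyl chloride (formed in the flask) | ClC(=O)c1cc(=O)c(-c2ccc(O[Si](C)(C)C(C)(C)C)c(O[Si](C)(C)C(C)(C)C)c2)co1 | intermediate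
9 | 1-{5-[3,4-bis(tert-butyldimethylsilyloxy)phenyl]-4-oxo-4H-pyran-2-yl}-2-diazoethan-1-one | O=C(C=[N+]=[N-])c1cc(=O)c(-c2ccc(O[Si](C)(C)C(C)(C)C)c(O[Si](C)(C)C(C)(C)C)c2)co1 | intermediate
10 | prenyl bromide (1-bromo-3-methylbut-2-ene) | CC(C)=CCBr | starting material
11 | 5-methylhex-4-en-1-yne | CC(C)=CCC#C | intermediate
12 | lithium 5-methylhex-4-en-1-yn-1-ide (formed in the flask) | [Li]C#CCC=C(C)C | intermediate
13 | lithium 5-methylhex-4-en-1-yn-1-olate (formed in the flask) | [Li]OC#CCC=C(C)C | intermediate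
14 | triisopropyl[(5-methylhex-4-en-1-yn-1-yl)oxy]silane | CC(C)=CCC#CO[Si](C(C)C)(C(C)C)C(C)C | intermediate
15 | {5-[3,4-bis(tert-butyldimethylsilyloxy)phenyl]-4-oxo-4H-pyran-2-yl}ketene (formed in the flask) | O=C=Cc1cc(=O)c(-c2ccc(O[Si](C)(C)C(C)(C)C)c(O[Si](C)(C)C(C)(C)C)c2)co1 | intermediate
16 | 4-{5-[3,4-bis(tert-butyldimethylsilyloxy)phenyl]-4-oxo-4H-pyran-2-yl}-2-(3-methylbut-2-en-1-yl)-3-(triisopropylsilyloxy)cyclobut-2-en-1-one (racemic, formed in the flask) | O=C1C(CC=C(C)C)=C(O[Si](C(C)C)(C(C)C)C(C)C)C1c1cc(=O)c(-c2ccc(O[Si](C)(C)C(C)(C)C)c(O[Si](C)(C)C(C)(C)C)c2)co1 | intermediate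
17 | (3E)-4-{5-[3,4-bis(tert-butyldimethylsilyloxy)phenyl]-4-oxo-4H-pyran-2-yl}-2-(3-methylbut-2-en-1-yl)-3-(triisopropylsilyloxy)buta-1,3-dien-1-one, pyranonyl cis to the ketene (formed in the flask) | O=C=C(CC=C(C)C)/C(O[Si](C(C)C)(C(C)C)C(C)C)=C\c1cc(=O)c(-c2ccc(O[Si](C)(C)C(C)(C)C)c(O[Si](C)(C)C(C)(C)C)c2)co1 | intermediate
18 | 3-[3,4-bis(tert-butyldimethylsilyloxy)phenyl]-6-(3-methylbut-2-en-1-yl)-7-(triisopropylsilyloxy)-4aH-chromene-4,5-dione (racemic keto tautomer, formed in the flask) | CC(C)=CCC1=C(O[Si](C(C)C)(C(C)C)C(C)C)C=C2OC=C(c3ccc(O[Si](C)(C)C(C)(C)C)c(O[Si](C)(C)C(C)(C)C)c3)C(=O)C2C1=O | intermediate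
19 | 3-[3,4-bis(tert-butyldimethylsilyloxy)phenyl]-5-hydroxy-6-(3-methylbut-2-en-1-yl)-7-(triisopropylsilyloxy)-4H-chromen-4-one | CC(C)=CCc1c(O[Si](C(C)C)(C(C)C)C(C)C)cc2occ(-c3ccc(O[Si](C)(C)C(C)(C)C)c(O[Si](C)(C)C(C)(C)C)c3)c(=O)c2c1O | intermediate
20 | 6-prenylorobol, 3-(3,4-dihydroxyphenyl)-5,7-dihydroxy-6-(3-methylbut-2-en-1-yl)-4H-chromen-4-one | CC(C)=CCc1c(O)cc2occ(-c3ccc(O)c(O)c3)c(=O)c2c1O | target

Total step count: 10. Longest linear sequence: 7 steps (steps 1, 2, 4, 5, 6, 9, 10).

Steps most likely to fail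

Step 9. Irradiation may consume material through light-induced rearrangement or dimerisation of the pyranone. The ketene may also self-condense before it meets the alkyne, or acylate the newly formed phenol while light is still on. The fallback generates the same ketene in the dark and sets out from diazo ketone 9. Silver-catalysed Wolff rearrangement in aqueous THF (PhCO2Ag, Et3N; Arndt–Eistert homologation) should give 2-{5-[3,4-bis(tert-butyldimethylsilyloxy)phenyl]-4-oxo-4H-pyran-2-yl}acetic acid F1. Oxalyl chloride with catalytic DMF should convert it into 2-{5-[3,4-bis(tert-butyldimethylsilyloxy)phenyl]-4-oxo-4H-pyran-2-yl}acetyl chloride F2. Slow addition of F2 to Et3N and siloxyalkyne 14 in toluene at rt should form ketene 15 by dehydrochlorination and trap it at once, as is known for ketenes and ynol ethers. The route is rejoined at cyclobutenone 16, which is heated at 80–110 °C to give 19.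

Step 6. Dipolar cycloaddition of diazomethane to the doubly activated pyranone double bond, or attack of chloride on the pyranone carbonyl during acid chloride formation, may compete with acylation. The fallback is a deacylative diazo transfer and sets out from acid 7. Coupling with N,O-dimethylhydroxylamine hydrochloride (EDC, N-methylmorpholine, CH2Cl2) should give N-methoxy-N-methyl-5-[3,4-bis(tert-butyldimethylsilyloxy)phenyl]-4-oxo-4H-pyran-2-carboxamide F3. MeMgBr in THF at −78 °C should give 2-acetyl-5-[3,4-bis(tert-butyldimethylsilyloxy)phenyl]-4H-pyran-4-one F4. Its lithium enolate (LiN(SiMe3)2, THF, −78 °C) is acylated with CF3CO2CH2CF3 to the unisolated 4,4,4-trifluoro-1-{5-[3,4-bis(tert-butyldimethylsilyloxy)phenyl]-4-oxo-4H-pyran-2-yl}butane-1,3-dione F5. Treatment of F5 with MsN3, Et3N and water in MeCN should transfer the diazo group with loss of the trifluoroacetyl group, and the route is rejoined at diazo ketone 9.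

Step 8. Oxygen transfer to the acetylide may be incomplete, the strongly basic medium may isomerise the doubly activated CH2 between alkyne and alkene, and the siloxyalkyne may hydrolyse on isolation. The fallback reaches the ynolate by Kowalski ester homologation and sets out from prenyl bromide 10, so it also bypasses step 7. Palladium-catalysed ethoxycarbonylation (PdCl2(PPh3)2, CO, EtOH, K2CO3) should give ethyl 4-methylpent-3-enoate F6, which can also be bought. Addition of LiCHBr2 (from CH2Br2 and lithium 2,2,6,6-tetramethylpiperidide, THF, −78 °C), then LiN(SiMe3)2 and n-BuLi with warming, should pass through lithium 1,1-dibromo-5-methylhexa-1,4-dien-2-olate F7. Bromine–lithium exchange and 1,2-shift of the prenyl group then give the ynolate, and the route is rejoined at lithium ynolate 13, which is silylated with TIPSOTf as in step 8 to give 14.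

Further compounds
F1 | step 9 | 2-{5-[3,4-bis(tert-butyldimethylsilyloxy)phenyl]-4-oxo-4H-pyran-2-yl}acetic acid | OC(=O)Cc1cc(=O)c(-c2ccc(O[Si](C)(C)C(C)(C)C)c(O[Si](C)(C)C(C)(C)C)c2)co1
F2 | step 9 | 2-{5-[3,4-bis(tert-butyldimethylsilyloxy)phenyl]-4-oxo-4H-pyran-2-yl}acetyl chloride | ClC(=O)Cc1cc(=O)c(-c2ccc(O[Si](C)(C)C(C)(C)C)c(O[Si](C)(C)C(C)(C)C)c2)co1
F3 | step 6 | N-methoxy-N-methyl-5-[3,4-bis(tert-butyldimethylsilyloxy)phenyl]-4-oxo-4H-pyran-2-carboxamide | CON(C)C(=O)c1cc(=O)c(-c2ccc(O[Si](C)(C)C(C)(C)C)c(O[Si](C)(C)C(C)(C)C)c2)co1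
F4 | step 6 | 2-acetyl-5-[3,4-bis(tert-butyldimethylsilyloxy)phenyl]-4H-pyran-4-one | CC(=O)c1cc(=O)c(-c2ccc(O[Si](C)(C)C(C)(C)C)c(O[Si](C)(C)C(C)(C)C)c2)co1
F5 | step 6 | 4,4,4-trifluoro-1-{5-[3,4-bis(tert-butyldimethylsilyloxy)phenyl]-4-oxo-4H-pyran-2-yl}butane-1,3-dione | O=C(CC(=O)C(F)(F)F)c1cc(=O)c(-c2ccc(O[Si](C)(C)C(C)(C)C)c(O[Si](C)(C)C(C)(C)C)c2)co1
F6 | step 8 | ethyl 4-methylpent-3-enoate | CCOC(=O)CC=C(C)C
F7 | step 8 | lithium 1,1-dibromo-5-methylhexa-1,4-dien-2-olate | [Li]OC(CC=C(C)C)=C(Br)Br
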